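**Plan**

- Retrosynthesis: after removal of the N-(2,4-dimethoxybenzyl) group and the two indole Boc groups, the pyrrole is cut at N1–C5 and C4–C5. This releases C5 with its acetyl group as an acetyl carbene (diazoacetone).
- Enabling feature: pyrrole C5 is a single carbon that bears only the acetyl group and is bonded only to N1 and C4. What remains, N1=C2(CO2Me)–C3(indolyl)=C4H(indolyl), is a 1-azadiene that already holds the ester and both indole rings.
- The azadiene is cut at C2=N (imine condensation), at the C3–indole bond (Suzuki coupling of an α-bromo enone) and at C3=C4 (Wittig olefination of N-Boc-indole-3-carboxaldehyde with a pyruvate ylide).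
- Forward: the four-carbon chain is made by Wittig reaction, brominated at C3, arylated and turned into the imine. The pyrrole, the only ring formed, arises in one flask by carbene capture at nitrogen, 1,5-electrocyclisation and DDQ dehydrogenation. Acid then removes all three N-protecting groups.
- Stereochemistry: the target has no stereocentre. Only alkene and imine geometry matter (E from the Wittig step, retained in the coupling; Z imine), and the two sp3 centres of the dihydropyrrole are erased on aromatisation.

Key step: step 7

Remark: tert-butyl 3-formylindole-1-carboxylate and the N-Boc indol-3-yl pinacol boronate are taken as commercial. The short-lived sp3 intermediates 7 and 17 are drawn as the expected anti and trans racemates; their configuration has no consequence.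

**Route**

Step 1
Reactants: 1 methyl bromopyruvate (methyl 3-bromo-2-oxopropanoate); 2 triphenylphosphine
Product: 4 methyl 2-oxo-3-(triphenylphosphoranylidene)propanoate, via phosphonium bromide 3 (not isolated)
Conditions: PPh3, CH2Cl2, rt; then aq. Na2CO3, rt
Reagents that add atoms: none
Why: SN2 quaternisation of triphenylphosphine by the primary α-bromo ketone, then deprotonation of the acidic phosphonium salt with carbonate, is the standard preparation of a stabilised acyl Wittig ylide.

Step 2
Reactants: 4 methyl 2-oxo-3-(triphenylphosphoranylidene)propanoate; 5 tert-butyl 3-formylindole-1-carboxylate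
Product: 6 methyl (E)-4-[1-(tert-butoxycarbonyl)indol-3-yl]-2-oxobut-3-enoate
Conditions: toluene, 90 °C
Reagents that add atoms: none
Why: Wittig olefination with a stabilised β-keto ylide attacks only the aldehyde and should give the (E)-enone, the usual entry to β,γ-unsaturated α-keto esters; the Boc group makes the indole aldehyde behave as an ordinary aryl aldehyde.

Step 3
Reactants: 6 methyl (E)-4-[1-(tert-butoxycarbonyl)indol-3-yl]-2-oxobut-3-enoate
Product: 8 methyl (Z)-3-bromo-4-[1-(tert-butoxycarbonyl)indol-3-yl]-2-oxobut-3-enoate, via dibromide 7 (not isolated)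
Conditions: Br2, CH2Cl2, 0 °C; then Et3N, 0 °C → rt
Reagents that add atoms: bromine, BrBr
Why: Bromine addition to the enone double bond followed by E1cB dehydrobromination (loss of the acidic C3–H and the benzylic C4 bromide) is the standard α-bromination of enones and should give the (Z)-bromoenone with bromine cis to the indole, the Boc group tempering the indole ring against bromination.

Step 4
Reactants: 8 methyl (Z)-3-bromo-4-[1-(tert-butoxycarbonyl)indol-3-yl]-2-oxobut-3-enoate; 9 tert-butyl 3-(4,4,5,5-tetramethyl-1,3,2-dioxaborolan-2-yl)indole-1-carboxylate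
Product: 10 methyl (E)-3,4-bis[1-(tert-butoxycarbonyl)indol-3-yl]-2-oxobut-3-enoate
Conditions: Pd(dppf)Cl2 (5 mol%), K3PO4, 1,4-dioxane/H2O (20:1), 60 °C
Reagents that add atoms: none
Why: Suzuki–Miyaura coupling of an α-bromo enone, an activated alkenyl halide for oxidative addition to zerovalent palladium, proceeds with retention of alkene geometry so that the two indoles end up cis; phosphate base and little water limit Boc loss, keto ester hydrolysis and protodeboronation.

Step 5
Reactants: 10 methyl (E)-3,4-bis[1-(tert-butoxycarbonyl)indol-3-yl]-2-oxobut-3-enoate; 11 2,4-dimethoxybenzylamine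
Product: 12 methyl (2Z,3E)-3,4-bis[1-(tert-butoxycarbonyl)indol-3-yl]-2-[(2,4-dimethoxybenzyl)imino]but-3-enoate
Conditions: 11 (1.1 equiv), TiCl4 (0.6 equiv), Et3N (3 equiv), CH2Cl2, 0 °C → rt; filtered and used crude
Reagents that add atoms: none
Why: TiCl4-mediated ketimine condensation activates the very electrophilic keto carbonyl for 1,2-addition and removes water, the usual way from enones to 1-azadienes; the benzyl group should settle syn to the ester, away from the twisted trisubstituted alkene.

Step 6
Reactants: 13 pentane-2,4-dione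
Product: 15 diazoacetone (1-diazopropan-2-one), via 3-diazopentane-2,4-dione 14 (not isolated)
Conditions: 4-acetamidobenzenesulfonyl azide, Et3N, MeCN, 0 °C → rt; then aq. KOH, rt; used as a CH2Cl2 solution
Reagents that add atoms: 4-acetamidobenzenesulfonyl azide, CC(=O)Nc1ccc(S(=O)(=O)N=[N+]=[N-])cc1
Why: Regitz diazo transfer to the 1,3-diketone followed by hydroxide deacylation (retro-Claisen loss of one acetyl group) is the standard diazomethane-free preparation of a terminal diazo ketone.

Step 7
Reactants: 12 methyl (2Z,3E)-3,4-bis[1-(tert-butoxycarbonyl)indol-3-yl]-2-[(2,4-dimethoxybenzyl)imino]but-3-enoate; 15 diazoacetone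
Product: 18 methyl 5-acetyl-1-(2,4-dimethoxybenzyl)-3,4-bis[1-(tert-butoxycarbonyl)indol-3-yl]pyrrole-2-carboxylate, via azomethine ylide 16 (not isolated), via dihydropyrrole 17 (not isolated)
Conditions: Rh2(OAc)4 (2 mol%), CH2Cl2, 40 °C, slow addition of 15 (2–3 equiv); then DDQ (1.1 equiv), 0 °C → rt
Reagents that add atoms: none
Why: Rh2(OAc)4 decomposes 15 with loss of N2 to an electrophilic acetyl carbenoid of divalent rhodium, which the imine nitrogen lone pair of 12 intercepts to give azomethine ylide 16 (N1–C5 bond). The ylide is conjugated with C3=C4 and closes by a thermally allowed, disrotatory six-electron 1,5-electrocyclisation (formally 5-endo-trig at C4) that forms C4–C5 and the 4,5-dihydropyrrole 17; DDQ then takes hydride from C5 and the C4 proton is lost, giving the aromatic pyrrole. The closest known reaction type is the dirhodium- or copper-carbenoid [4+1] annulation of α,β-unsaturated imines to dihydropyrroles through azomethine ylides. No stereocentre survives: the two sp3 centres of 17 (trans expected) are erased on oxidation. The step needs five-ring closure at C4 in preference to aziridine formation or closure through the acetyl oxygen to a 4-oxazoline, attack at the imine nitrogen in preference to the indole 2,3-bonds and the dimethoxyarene, and little carbene dimerisation. These are secured by the (2Z) imine geometry that points the lone pair toward the alkene, the s-cis azadiene with hydrogen as the inside substituent at C4, the reversibility of oxazoline formation against the oxidation-trapped C–C closure, the deactivating Boc groups and the slow addition of 15.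

Step 8
Reactants: 18 methyl 5-acetyl-1-(2,4-dimethoxybenzyl)-3,4-bis[1-(tert-butoxycarbonyl)indol-3-yl]pyrrole-2-carboxylate
Product: 19 methyl 5-acetyl-3,4-di(1H-indol-3-yl)-1H-pyrrole-2-carboxylate
Conditions: TFA/anisole (10:1), 60 °C
Reagents that add atoms: none
Why: Acidolysis removes both indole N-Boc carbamates as isobutene and CO2 and ionises the electron-rich 2,4-dimethoxybenzyl group from the weakly basic diacylpyrrole nitrogen as a stabilised benzyl cation, which anisole traps by Friedel–Crafts alkylation, while the methyl ester and the acetyl group should be untouched.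

**Compound list**

1 | methyl bromopyruvate (methyl 3-bromo-2-oxopropanoate) | COC(=O)C(=O)CBr | starting material
2 | triphenylphosphine | c1ccc(P(c2ccccc2)c2ccccc2)cc1 | starting material
3 | (3-methoxy-2,3-dioxopropyl)triphenylphosphonium bromide | COC(=O)C(=O)C[P+](c1ccccc1)(c1ccccc1)c1ccccc1.[Br-] | intermediate
4 | methyl 2-oxo-3-(triphenylphosphoranylidene)propanoate | COC(=O)C(=O)C=P(c1ccccc1)(c1ccccc1)c1ccccc1 | intermediate
5 | tert-butyl 3-formylindole-1-carboxylate | CC(C)(C)OC(=O)n1cc(C=O)c2ccccc12 | starting material
6 | methyl (E)-4-[1-(tert-butoxycarbonyl)indol-3-yl]-2-oxobut-3-enoate | COC(=O)C(=O)/C=C/c1cn(C(=O)OC(C)(C)C)c2ccccc12 | intermediate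
7 | methyl anti-3,4-dibromo-4-[1-(tert-butoxycarbonyl)indol-3-yl]-2-oxobutanoate (racemic, one enantiomer drawn) | COC(=O)C(=O)[C@H](Br)[C@H](Br)c1cn(C(=O)OC(C)(C)C)c2ccccc12 | intermediate
8 | methyl (Z)-3-bromo-4-[1-(tert-butoxycarbonyl)indol-3-yl]-2-oxobut-3-enoate | COC(=O)C(=O)/C(Br)=C/c1cn(C(=O)OC(C)(C)C)c2ccccc12 | intermediate
9 | tert-butyl 3-(4,4,5,5-tetramethyl-1,3,2-dioxaborolan-2-yl)indole-1-carboxylate | CC(C)(C)OC(=O)n1cc(B2OC(C)(C)C(C)(C)O2)c2ccccc12 | starting material
10 | methyl (E)-3,4-bis[1-(tert-butoxycarbonyl)indol-3-yl]-2-oxobut-3-enoate (the two indoles cis) | COC(=O)C(=O)/C(=C/c1cn(C(=O)OC(C)(C)C)c2ccccc12)c1cn(C(=O)OC(C)(C)C)c2ccccc12 | intermediate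
11 | 2,4-dimethoxybenzylamine | COc1ccc(CN)c(OC)c1 | starting material
12 | methyl (2Z,3E)-3,4-bis[1-(tert-butoxycarbonyl)indol-3-yl]-2-[(2,4-dimethoxybenzyl)imino]but-3-enoate (benzyl group syn to the ester) | COC(=O)C(=N\Cc1ccc(OC)cc1OC)/C(=C/c1cn(C(=O)OC(C)(C)C)c2ccccc12)c1cn(C(=O)OC(C)(C)C)c2ccccc12 | intermediate
13 | pentane-2,4-dione | CC(=O)CC(C)=O | starting material
14 | 3-diazopentane-2,4-dione | CC(=O)C(=[N+]=[N-])C(C)=O | intermediate
15 | diazoacetone (1-diazopropan-2-one) | CC(=O)C=[N+]=[N-] | intermediate
16 | azomethine ylide: the iminium nitrogen of 12 carries an added CH(−)–C(=O)CH3 carbon, syn to the C3=C4 bond | COC(=O)C(=[N+](\Cc1ccc(OC)cc1OC)[CH-]C(C)=O)/C(=C/c1cn(C(=O)OC(C)(C)C)c2ccccc12)c1cn(C(=O)OC(C)(C)C)c2ccccc12 | intermediate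
17 | methyl trans-5-acetyl-1-(2,4-dimethoxybenzyl)-3,4-bis[1-(tert-butoxycarbonyl)indol-3-yl]-4,5-dihydro-1H-pyrrole-2-carboxylate (racemic, one enantiomer drawn) | COC(=O)C1=C(c2cn(C(=O)OC(C)(C)C)c3ccccc23)[C@@H](c2cn(C(=O)OC(C)(C)C)c3ccccc23)[C@H](C(C)=O)N1Cc1ccc(OC)cc1OC | intermediate
18 | methyl 5-acetyl-1-(2,4-dimethoxybenzyl)-3,4-bis[1-(tert-butoxycarbonyl)indol-3-yl]pyrrole-2-carboxylate | COC(=O)c1n(Cc2ccc(OC)cc2OC)c(C(C)=O)c(-c2cn(C(=O)OC(C)(C)C)c3ccccc23)c1-c1cn(C(=O)OC(C)(C)C)c2ccccc12 | intermediate
19 | methyl 5-acetyl-3,4-di(1H-indol-3-yl)-1H-pyrrole-2-carboxylate | COC(=O)c1[nH]c(C(C)=O)c(-c2c[nH]c3ccccc23)c1-c1c[nH]c2ccccc12 | target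

**Counts**

Total step count: 8.
Longest linear sequence: 7 steps (1, 2, 3, 4, 5, 7, 8); step 6 is a one-step side branch.

**Steps most likely to fail**

Step 7. The ylide may close to the three-membered ring or through the acetyl oxygen instead of at C4, the carbene may dimerise or the basic imine may inhibit the catalyst, and the imine may hydrolyse before capture. The fallback sets out from 10 and returns at 19; it makes the same ylide-type intermediate without a carbene. Keto ester 10 would be condensed with aminoacetone hydrochloride in pyridine over 4 Å molecular sieves to give methyl (2Z,3E)-3,4-bis[1-(tert-butoxycarbonyl)indol-3-yl]-2-[(2-oxopropyl)imino]but-3-enoate F1. On warming to about 60 °C in the same medium this should undergo prototropy to the N–H azomethine ylide and 1,5-electrocyclisation to methyl trans-5-acetyl-3,4-bis[1-(tert-butoxycarbonyl)indol-3-yl]-4,5-dihydro-1H-pyrrole-2-carboxylate F2. This is the known cyclocondensation of enones with α-amino nitriles, esters or ketones. DDQ in CH2Cl2 would dehydrogenate it to methyl 5-acetyl-3,4-bis[1-(tert-butoxycarbonyl)indol-3-yl]-1H-pyrrole-2-carboxylate F3, and TFA in CH2Cl2 at room temperature would remove the two Boc groups to give 19.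

Step 5. The amine may add in conjugate fashion at C4, aminolyse the activated methyl ester, the Lewis acid may strip a Boc group, or base may shift the benzylic imine to its 2-aza-allyl tautomer. The fallback sets out from 10 (with amine 11) and returns at 12; it forms the C=N bond by aza-Wittig reaction under neutral conditions. Amine 11 would be converted by diazo transfer (imidazole-1-sulfonyl azide hydrogen sulfate, K2CO3, CuSO4 cat., MeOH) into 1-(azidomethyl)-2,4-dimethoxybenzene F4. Staudinger reaction with PPh3 in THF would give N-(2,4-dimethoxybenzyl)iminotriphenylphosphorane F5, which should react with the keto carbonyl of 10 in toluene at 60 °C to give 12 and triphenylphosphine oxide.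

Step 4. The indolyl boronate may protodeboronate, and the base may hydrolyse the α-keto ester or cleave a Boc group before transmetalation. The fallback sets out from 8 and returns at 10; it replaces the base-activated boron nucleophile by a neutral tin nucleophile. Commercial tert-butyl 3-bromoindole-1-carboxylate would be stannylated with (Bu3Sn)2 and Pd(PPh3)4 in toluene at 100 °C to give tert-butyl 3-(tributylstannyl)indole-1-carboxylate F6. Stille coupling with 8 (Pd2(dba)3, AsPh3, CuI, DMF, rt → 40 °C) should deliver 10 with retention of alkene geometry and without base.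

**Further compounds**

F1 | step 7 | methyl (2Z,3E)-3,4-bis[1-(tert-butoxycarbonyl)indol-3-yl]-2-[(2-oxopropyl)imino]but-3-enoate | COC(=O)C(=N\CC(C)=O)/C(=C/c1cn(C(=O)OC(C)(C)C)c2ccccc12)c1cn(C(=O)OC(C)(C)C)c2ccccc12
F2 | step 7 | methyl trans-5-acetyl-3,4-bis[1-(tert-butoxycarbonyl)indol-3-yl]-4,5-dihydro-1H-pyrrole-2-carboxylate (racemic, one enantiomer drawn) | COC(=O)C1=C(c2cn(C(=O)OC(C)(C)C)c3ccccc23)[C@@H](c2cn(C(=O)OC(C)(C)C)c3ccccc23)[C@H](C(C)=O)N1
F3 | step 7 | methyl 5-acetyl-3,4-bis[1-(tert-butoxycarbonyl)indol-3-yl]-1H-pyrrole-2-carboxylate | COC(=O)c1[nH]c(C(C)=O)c(-c2cn(C(=O)OC(C)(C)C)c3ccccc23)c1-c1cn(C(=O)OC(C)(C)C)c2ccccc12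
F4 | step 5 | 1-(azidomethyl)-2,4-dimethoxybenzene | COc1ccc(CN=[N+]=[N-])c(OC)c1
F5 | step 5 | N-(2,4-dimethoxybenzyl)iminotriphenylphosphorane | COc1ccc(CN=P(c2ccccc2)(c2ccccc2)c2ccccc2)c(OC)c1
F6 | step 4 | tert-butyl 3-(tributylstannyl)indole-1-carboxylate | CCCC[Sn](CCCC)(CCCC)c1cn(C(=O)OC(C)(C)C)c2ccccc12
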